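## Analysis of the target

The target (22) is a 5,7-dihydroxyflavanone in which ring A is a phloroglucinol-type benzene and ring C is the dihydropyranone formed by O1, C2, C3, C4, C4a and C8a. Ring B is a pentasubstituted benzene that carries the 2'-hydroxyl, a 2,2-dimethyl-2H-pyran (ring D, fused at C3'–C4' with its oxygen on C4') and a prenyl group on C5'. The only stereocentre is C2, of (S) configuration, so nothing else in the molecule can relay or correct it. C2 is fragile, because ring B has oxygen ortho (O2') and para (O4') to C1' and the C2–O1 bond therefore ionises easily, and because a flavanone can open to the chalcone under base and reclose without memory of configuration. The prenyl alkene and the ring D alkene exclude hydrogenolysis, electrophilic halogen, strong oxidants and strong acid late in the route. The difficulty is therefore to set C2 once, by a method that does not depend on the crowded ring B, and then to complete ring C without breaking a bond at C2. The plan rests on three atoms of ring C: the carbonyl carbon C4 on ring A can be introduced as a masked acyl nucleophile, while the methylene C3 and the oxygen-bearing C2 together have the shape of a monosubstituted oxirane whose oxygen ends up as O1. The remaining bond of ring C, O1–C8a, lies ortho to the ketone and can be closed by displacing fluoride from ring A.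

## Retrosynthetic reasoning

**22 to 21.** The three phenols of 22 are masked as methoxymethyl ethers in (S)-5,7-bis(methoxymethoxy)-2-[5-(methoxymethoxy)-2,2-dimethyl-8-(3-methylbut-2-enyl)-2H-chromen-6-yl]chroman-4-one (21). Acetal ethers survive alkyllithium, hydride-transfer, alkylating and strongly basic conditions and are removed without hydrogen or oxidant. The forward step must cleave three acetals without opening ring C.

**21 to 19.** Ring C is opened at O1–C8a, not at O1–C2. A closure at C2, by conjugate addition of a ring A phenoxide to an enone or by displacement at the benzylic carbon, would make or invert the stereocentre at the most ionisable carbon of the molecule. Cutting at C8a leaves the C2–O bond intact, so the configuration carries through with retention. This requires a leaving group on ring A: fluorine at C8a in the β-hydroxy ketone 19, activated by the ortho ketone. The two acetal oxygens at C5 and C7 are meta to the reacting carbon and do not oppose the addition. The forward step is a six-membered ring closure by the alkoxide 20.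

**19 to 18.** The ketone of 19 is masked as the 1,3-dithiane 18. The mask is more than a protecting device: it reverses the polarity of C4 so that this carbon can act as the nucleophile in the fragment union.

**18 to 6 and 16.** The C3–C4 bond is cut. It is the one carbon–carbon bond of ring C that joins the two aromatic halves without involving C2, and it divides the molecule into two fragments of similar size, each derived from an aromatic aldehyde. The nucleophile is the lithiated dithiane 17 made from 6; the electrophile is the (R)-epoxide 16, which already carries C2 with its oxygen. The forward reaction must open the epoxide at the CH2 terminus only.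

**16 to 15 to 14.** The epoxide is traced to the (R)-chlorohydrin 15 and this to the α-chloroketone 14. C2 is thereby created in a ketone reduction whose facial selectivity depends only on the difference between an aryl group and a CH2Cl group. Transfer hydrogenation leaves the two alkenes alone, whereas an oxidative route to the epoxide from a vinyl arene would attack the prenyl and ring D alkenes first.

**14 to 13 to 12.** The chloroketone is taken back through the racemic chlorohydrin 13 to the aldehyde 12, the CH2Cl carbon being added as a carbenoid. An electrophilic chlorination next to a ketone is avoided because it would not spare the electron-rich alkenes.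

**12 to 11 to 10.** The prenyl–aryl bond at C8 of the chromene (C5' of the target) is cut to the bromide 11 and, behind it, the free phenol 10. A cross-coupling fixes the position of the prenyl group through the position of the halogen; direct electrophilic prenylation of such a phenol is not regioselective.

**10 to 7 and 8.** Ring D is cut at its O–C(CH3)2 bond and at the bond from C4 to the arene, giving 5-bromo-2,4-dihydroxybenzaldehyde (7) and 3-methylbut-2-enal (8). The bromine of 7 blocks C5, so only the carbon between the two hydroxyls can condense. The hydrogen bond from the 2-hydroxyl to the formyl group leaves the 4-oxygen to enter the pyran via the dienone 9.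

**6 to 5 to 3 to 1.** The acetal ethers of 6 are removed to the diol 5, the dithiane is opened to the aldehyde 3 and propane-1,3-dithiol (4), and the formyl carbon is cut from 5-fluororesorcinol (1). Formylation goes through the iminium salt 2 at the position between fluorine and hydroxyl, which is the position that places fluorine ortho to the future C4.

## Alternatives that were turned down

Alternative 1: ring B built by benzannulation. The disconnection takes ring B apart at C1'–C2', C2'–C3', C4'–C5' and C5'–C6'. In the forward step a diazo enone undergoes photochemical Wolff rearrangement to a vinylketene, which adds a siloxyalkyne; the cyclobutenone opens and the dienylketene electrocyclises to the phenol 2-(dimethoxymethyl)-4-(3-methylbut-2-enyl)-5-(triisopropylsilyloxy)phenol A1.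
- For it: in A1 the substitution pattern of ring B is fixed by the connectivity of the two partners, the two oxygens emerge differentiated, and no organotin reagent or linear-versus-branched question arises for the prenyl group. On these points it is stronger than the chosen route.
- Against it: A1 is only a masked ring B aldehyde without ring D. The key step spends a diazo transfer, a siloxyalkyne synthesis and a photolysis on an arene whose oxygenation pattern can be bought as 7. The vinylketene must also tolerate a prenyl alkene in the same molecule. Ring C and the only stereocentre are not addressed.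
- Comparison: the chosen route reaches the corresponding ring B aldehyde 12 in three steps from 7 and places its key step where the two halves are joined and the stereocentre is carried through, which A1 does not touch.

Alternative 2: ring C closed by carbene C–H insertion. The C2–C3 bond is cut. The diazomethyl ketone 2-diazo-1-{2,4-bis(tert-butyldimethylsilyloxy)-6-{[5-(tert-butyldimethylsilyloxy)-2,2-dimethyl-8-(3-methylbut-2-enyl)-2H-chromen-6-yl]methoxy}phenyl}ethanone A2 would give, with a chiral dirhodium tetracarboxylate such as Rh2(PTTL)4 of the appropriate hand, a carbene at C3 that inserts into a benzylic C–H bond of the ether and so forms the (S)-5,7,2'-tris-O-(tert-butyldimethylsilyl) derivative A3 of the target.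
- For it: A3 would hold ring C and C2 after a single catalytic step, and the two halves of A2 are joined by a simple O-benzylation. That is a more economical union than a dithiane alkylation followed by unmasking.
- Against it: in the carbene derived from A2 the ether oxygen is placed to close a five-membered oxonium ylide, and a 1,2-benzyl shift to a 2-benzylbenzofuran-3-one is expected to outrun the six-membered C–H insertion that leads to A3. Acceptor-only carbenes give poor enantiocontrol in such insertions. The two electron-rich alkenes of A2 are open to cyclopropanation.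
- Comparison: the chosen route takes C2 from a ketone reduction of a well-studied type and never forms a bond at C2 afterwards, whereas the route through A2 and A3 stakes both the ring and the stereocentre on one uncertain insertion.

Alternative 3: late prenyl transfer to C5'. The C5'–prenyl bond is cut. The 2'-O-prenyl ether (S)-5,7-bis(methoxymethoxy)-2-[2,2-dimethyl-5-(3-methylbut-2-enyloxy)-2H-chromen-6-yl]chroman-4-one A4 would undergo a Claisen shift to an ortho dienone and a Cope shift on to the para position, giving the (S)-5,7-bis-O-methoxymethyl derivative A5 of the target with the 2'-phenol set free.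
- For it: the prenyl group of A4 is spared every earlier step, no tin reagent and no aryl bromide are needed, and A5 emerges with the 2'-hydroxyl released without a deprotection. In atom economy and protecting-group count it is stronger than the chosen route.
- Against it: both ortho positions of O2' in A4 (C1' and C3') are substituted, so the relay must pass through a quaternary dienone, at C1' next to the C2 stereocentre or at C3' on the ring D junction. The heat needed for two consecutive shifts acts on a flavanone whose C2–O1 bond is the weakest point of the molecule, and the phenol released in A5 makes ring opening to the chalcone easier. Ring D can also open by retro-electrocyclisation at such temperatures.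
- Comparison: the chosen route installs the prenyl group on the robust aldehyde 11 by cross-coupling and keeps the stereocentre away from heat, which the passage from A4 to A5 cannot do.

Key step: step 11

Assumption: 5-bromo-2,4-dihydroxybenzaldehyde (7) is taken as a purchasable compound; all steps with n-BuLi, MeLi·LiBr and KN(SiMe3)2 are run under argon in dry solvents.

## Route

Step 1
Reactants: 1 5-fluorobenzene-1,3-diol (5-fluororesorcinol)
Product: 3 2-fluoro-4,6-dihydroxybenzaldehyde, via aryl iminium chloride 2 (not isolated)
Conditions: POCl3, DMF, MeCN, 0 °C to rt; then H2O, 50 °C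
Reagents that add atoms: N,N-dimethylformamide, CN(C)C=O; water, O
Why: Vilsmeier–Haack formylation. The chloroiminium electrophile attacks the carbon para to one hydroxyl and ortho to the other, the site between the two hydroxyls being disfavoured for this bulky electrophile, and water hydrolyses iminium salt 2 to the aldehyde.

Step 2
Reactants: 3 2-fluoro-4,6-dihydroxybenzaldehyde; 4 propane-1,3-dithiol
Product: 5 2-(2-fluoro-4,6-dihydroxyphenyl)-1,3-dithiane
Conditions: BF3·OEt2, CH2Cl2–THF, 0 °C to rt
Reagents that add atoms: none
Why: Lewis-acid-promoted dithioacetalisation. It is done before protection because free phenols tolerate BF3·OEt2 whereas methoxymethyl ethers would not.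

Step 3
Reactants: 5 2-(2-fluoro-4,6-dihydroxyphenyl)-1,3-dithiane
Product: 6 2-[2-fluoro-4,6-bis(methoxymethoxy)phenyl]-1,3-dithiane
Conditions: MOMCl, iPr2NEt, CH2Cl2, 0 °C to rt
Reagents that add atoms: chloromethyl methyl ether (MOMCl), COCCl
Why: O-alkylation of both phenols (Williamson type). With the aldehyde masked no phenol is chelated, so an amine base is enough, and the thioacetal sulfurs are far weaker nucleophiles than the phenoxides.

Step 4
Reactants: 7 5-bromo-2,4-dihydroxybenzaldehyde; 8 3-methylbut-2-enal
Product: 10 8-bromo-5-hydroxy-2,2-dimethyl-2H-chromene-6-carbaldehyde, via quinone methide dienone 9 (not isolated)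
Conditions: ethylenediammonium diacetate (20 mol %), toluene, 110 °C
Reagents that add atoms: none
Why: Chromenylation of a resorcinol with an enal: Knoevenagel-type condensation at the only free activated carbon (between the hydroxyls; C5 is blocked by bromine), loss of water to dienone 9 and oxa-6π electrocyclisation. The 4-oxygen closes the pyran because the 2-hydroxyl stays hydrogen-bonded to the formyl group.

Step 5
Reactants: 10 8-bromo-5-hydroxy-2,2-dimethyl-2H-chromene-6-carbaldehyde
Product: 11 8-bromo-5-(methoxymethoxy)-2,2-dimethyl-2H-chromene-6-carbaldehyde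
Conditions: NaH, MOMCl, DMF, 0 °C to rt
Reagents that add atoms: chloromethyl methyl ether (MOMCl), COCCl
Why: O-alkylation of a phenol. NaH is used because this hydroxyl is chelated to the aldehyde and reacts sluggishly with amine bases.

Step 6
Reactants: 11 8-bromo-5-(methoxymethoxy)-2,2-dimethyl-2H-chromene-6-carbaldehyde
Product: 12 5-(methoxymethoxy)-2,2-dimethyl-8-(3-methylbut-2-enyl)-2H-chromene-6-carbaldehyde
Conditions: Bu3SnCH2CH=CMe2, Pd(PPh3)4 (5 mol %), DMF, 90 °C
Reagents that add atoms: tributyl(3-methylbut-2-enyl)stannane, CCCC[Sn](CCCC)(CCCC)CC=C(C)C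
Why: Stille cross-coupling of an aryl bromide with an allyl-type stannane. Reductive elimination from the η3-prenyl aryl palladium intermediate takes place at the less substituted terminus, which should give the linear prenyl arene; the aldehyde and the ring D alkene are tolerated.

Step 7
Reactants: 12 5-(methoxymethoxy)-2,2-dimethyl-8-(3-methylbut-2-enyl)-2H-chromene-6-carbaldehyde
Product: 13 rac-2-chloro-1-[5-(methoxymethoxy)-2,2-dimethyl-8-(3-methylbut-2-enyl)-2H-chromen-6-yl]ethanol
Conditions: ICH2Cl, MeLi·LiBr, THF, −78 °C; AcOH, −78 °C
Reagents that add atoms: chloroiodomethane, ClCI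
Why: Carbenoid addition to an aldehyde. Chloromethyllithium is generated by iodine–lithium exchange in the presence of 12 and adds to the carbonyl faster than it decomposes; the cold acidic quench keeps the chlorohydrin from closing to racemic epoxide.

Step 8
Reactants: 13 rac-2-chloro-1-[5-(methoxymethoxy)-2,2-dimethyl-8-(3-methylbut-2-enyl)-2H-chromen-6-yl]ethanol
Product: 14 2-chloro-1-[5-(methoxymethoxy)-2,2-dimethyl-8-(3-methylbut-2-enyl)-2H-chromen-6-yl]ethanone
Conditions: Dess–Martin periodinane, CH2Cl2, 0 °C to rt
Reagents that add atoms: none
Why: Dess–Martin oxidation of a secondary benzylic alcohol. The reagent is neutral and leaves the alkenes, the acetal and the C–Cl bond alone.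

Step 9
Reactants: 14 2-chloro-1-[5-(methoxymethoxy)-2,2-dimethyl-8-(3-methylbut-2-enyl)-2H-chromen-6-yl]ethanone
Product: 15 (R)-2-chloro-1-[5-(methoxymethoxy)-2,2-dimethyl-8-(3-methylbut-2-enyl)-2H-chromen-6-yl]ethanol
Conditions: RuCl(p-cymene)[(S,S)-TsDPEN] (1 mol %), HCO2H–Et3N (5:2), EtOAc, rt
Reagents that add atoms: none
Why: Noyori asymmetric transfer hydrogenation of an aryl chloromethyl ketone. The (S,S) ligand places the aryl group against the η6-arene (CH/π contact) and delivers hydride to the face that gives the (R)-chlorohydrin, the same spatial sense as for aryl methyl ketones. Alkenes and the C–Cl bond are not reduced under transfer conditions.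

Step 10
Reactants: 15 (R)-2-chloro-1-[5-(methoxymethoxy)-2,2-dimethyl-8-(3-methylbut-2-enyl)-2H-chromen-6-yl]ethanol
Product: 16 (R)-2-[5-(methoxymethoxy)-2,2-dimethyl-8-(3-methylbut-2-enyl)-2H-chromen-6-yl]oxirane
Conditions: K2CO3, MeOH, 0 °C to rt
Reagents that add atoms: none
Why: Intramolecular Williamson closure: the alkoxide displaces chloride at the CH2 carbon, so the stereocentre is not involved and stays (R). The acid-sensitive epoxide is purified on base-washed silica and used at once.

Step 11
Reactants: 6 2-[2-fluoro-4,6-bis(methoxymethoxy)phenyl]-1,3-dithiane; 16 (R)-2-[5-(methoxymethoxy)-2,2-dimethyl-8-(3-methylbut-2-enyl)-2H-chromen-6-yl]oxirane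
Product: 18 (S)-2-{2-[2-fluoro-4,6-bis(methoxymethoxy)phenyl]-1,3-dithian-2-yl}-1-[5-(methoxymethoxy)-2,2-dimethyl-8-(3-methylbut-2-enyl)-2H-chromen-6-yl]ethanol, via 2-lithio dithiane 17 (not isolated)
Conditions: n-BuLi (1.1 equiv), THF, −78 to −30 °C; then 16, −78 to 0 °C; aq NH4Cl
Reagents that add atoms: none
Why: Corey–Seebach umpolung: n-BuLi removes the dithiane C2 proton of 6 (1.2 equiv), the most acidic C–H of the molecule and one held near the base by the flanking fluorine and acetal oxygen, to give the tertiary carbanion 17. Carbanion 17 then attacks the unsubstituted CH2 carbon of epoxide 16 in an SN2 opening assisted by lithium on the epoxide oxygen, which forms the C3–C4 bond and leaves a lithium alkoxide that is protonated on work-up. The closest known reaction type is the alkylation of 2-lithio-2-aryl-1,3-dithianes with terminal epoxides, aryl oxiranes included. The step closes none of the rings of 22; the dithiane ring is only a temporary device that lets C4 react as a nucleophile. No stereocentre is created: the C2–O bond of 16 is untouched, and the descriptor changes from (R) to (S) only because the CH2 group loses its oxygen and falls below the aryl group in priority. The step needs attack at the terminal and not the benzylic epoxide carbon, which the bulk of the fully substituted carbanion, the ortho acetal group beside the benzylic carbon and the absence of any Lewis acid stronger than lithium should secure. It also needs metalation at the dithiane carbon and not at the ring positions next to fluorine, which the difference in acidity, the slight excess of 6 over n-BuLi and a temperature held at or below −30 °C until the epoxide is added should secure.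

Step 12
Reactants: 18 (S)-2-{2-[2-fluoro-4,6-bis(methoxymethoxy)phenyl]-1,3-dithian-2-yl}-1-[5-(methoxymethoxy)-2,2-dimethyl-8-(3-methylbut-2-enyl)-2H-chromen-6-yl]ethanol
Product: 19 (S)-1-[2-fluoro-4,6-bis(methoxymethoxy)phenyl]-3-hydroxy-3-[5-(methoxymethoxy)-2,2-dimethyl-8-(3-methylbut-2-enyl)-2H-chromen-6-yl]propan-1-one
Conditions: MeI, CaCO3, MeCN–H2O (9:1), 45 °C
Reagents that add atoms: water, O
Why: Alkylative hydrolysis of a dithiane: S-methylation, opening to a thionium ion stabilised by the electron-rich arene, and capture by water. No oxidant or thiophilic metal is present that could attack the prenyl or ring D alkene, and CaCO3 keeps the medium from turning acidic.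

Step 13
Reactants: 19 (S)-1-[2-fluoro-4,6-bis(methoxymethoxy)phenyl]-3-hydroxy-3-[5-(methoxymethoxy)-2,2-dimethyl-8-(3-methylbut-2-enyl)-2H-chromen-6-yl]propan-1-one
Product: 21 (S)-5,7-bis(methoxymethoxy)-2-[5-(methoxymethoxy)-2,2-dimethyl-8-(3-methylbut-2-enyl)-2H-chromen-6-yl]chroman-4-one, via potassium alkoxide 20 (not isolated)
Conditions: KN(SiMe3)2 (1.0 equiv), THF, −78 to 0 °C
Reagents that add atoms: none
Why: Intramolecular nucleophilic aromatic substitution (addition–elimination) of an ortho-fluoroaryl ketone by an alkoxide, a six-membered closure that forms O1–C8a. The ketone stabilises the anionic intermediate and is drawn into the ring plane by the closure itself, and the acetal oxygens are meta to the carbon attacked. The C2–O bond is not broken, so C2 stays (S); one equivalent of strong base at low temperature forms the alkoxide without leaving free base to enolise the ketone.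

Step 14
Reactants: 21 (S)-5,7-bis(methoxymethoxy)-2-[5-(methoxymethoxy)-2,2-dimethyl-8-(3-methylbut-2-enyl)-2H-chromen-6-yl]chroman-4-one
Product: 22 (S)-5,7-dihydroxy-2-[5-hydroxy-2,2-dimethyl-8-(3-methylbut-2-enyl)-2H-chromen-6-yl]chroman-4-one
Conditions: HCl (3 M aq), MeOH–THF, 40 °C
Reagents that add atoms: none
Why: Acid-catalysed acetal exchange transfers the three methoxymethyl groups to methanol. The prenyl group has no free phenol ortho to it (its neighbours are the carbon bearing the ring D ether oxygen and a CH), so acid-induced chroman formation is not available, and the conditions are kept mild to spare the C2–O1 bond.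

## Compound list

1 | 5-fluorobenzene-1,3-diol (5-fluororesorcinol) | Oc1cc(O)cc(F)c1 | starting material
2 | N-[(2-fluoro-4,6-dihydroxyphenyl)methylidene]-N-methylmethanaminium chloride | C[N+](C)=Cc1c(F)cc(O)cc1O.[Cl-] | intermediate
3 | 2-fluoro-4,6-dihydroxybenzaldehyde | O=Cc1c(F)cc(O)cc1O | intermediate
4 | propane-1,3-dithiol | SCCCS | starting material
5 | 2-(2-fluoro-4,6-dihydroxyphenyl)-1,3-dithiane | Oc1cc(F)c(C2SCCCS2)c(O)c1 | intermediate
6 | 2-[2-fluoro-4,6-bis(methoxymethoxy)phenyl]-1,3-dithiane | COCOc1cc(F)c(C2SCCCS2)c(OCOC)c1 | intermediate
7 | 5-bromo-2,4-dihydroxybenzaldehyde | O=Cc1cc(Br)c(O)cc1O | starting material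
8 | 3-methylbut-2-enal | CC(C)=CC=O | starting material
9 | 5-bromo-2-hydroxy-3-(3-methylbut-2-enylidene)-4-oxocyclohexa-1,5-diene-1-carbaldehyde | O=CC1=C(O)C(=CC=C(C)C)C(=O)C(Br)=C1 | intermediate
10 | 8-bromo-5-hydroxy-2,2-dimethyl-2H-chromene-6-carbaldehyde | O=Cc1cc(Br)c2OC(C)(C)C=Cc2c1O | intermediate
11 | 8-bromo-5-(methoxymethoxy)-2,2-dimethyl-2H-chromene-6-carbaldehyde | O=Cc1cc(Br)c2OC(C)(C)C=Cc2c1OCOC | intermediate
12 | 5-(methoxymethoxy)-2,2-dimethyl-8-(3-methylbut-2-enyl)-2H-chromene-6-carbaldehyde | O=Cc1cc(CC=C(C)C)c2OC(C)(C)C=Cc2c1OCOC | intermediate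
13 | rac-2-chloro-1-[5-(methoxymethoxy)-2,2-dimethyl-8-(3-methylbut-2-enyl)-2H-chromen-6-yl]ethanol | OC(CCl)c1cc(CC=C(C)C)c2OC(C)(C)C=Cc2c1OCOC | intermediate
14 | 2-chloro-1-[5-(methoxymethoxy)-2,2-dimethyl-8-(3-methylbut-2-enyl)-2H-chromen-6-yl]ethanone | O=C(CCl)c1cc(CC=C(C)C)c2OC(C)(C)C=Cc2c1OCOC | intermediate
15 | (R)-2-chloro-1-[5-(methoxymethoxy)-2,2-dimethyl-8-(3-methylbut-2-enyl)-2H-chromen-6-yl]ethanol | O[C@@H](CCl)c1cc(CC=C(C)C)c2OC(C)(C)C=Cc2c1OCOC | intermediate
16 | (R)-2-[5-(methoxymethoxy)-2,2-dimethyl-8-(3-methylbut-2-enyl)-2H-chromen-6-yl]oxirane | C1O[C@@H]1c1cc(CC=C(C)C)c2OC(C)(C)C=Cc2c1OCOC | intermediate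
17 | 2-lithio-2-[2-fluoro-4,6-bis(methoxymethoxy)phenyl]-1,3-dithiane | [Li]C1(SCCCS1)c1c(F)cc(OCOC)cc1OCOC | intermediate
18 | (S)-2-{2-[2-fluoro-4,6-bis(methoxymethoxy)phenyl]-1,3-dithian-2-yl}-1-[5-(methoxymethoxy)-2,2-dimethyl-8-(3-methylbut-2-enyl)-2H-chromen-6-yl]ethanol | O[C@@H](CC1(SCCCS1)c1c(F)cc(OCOC)cc1OCOC)c1cc(CC=C(C)C)c2OC(C)(C)C=Cc2c1OCOC | intermediate
19 | (S)-1-[2-fluoro-4,6-bis(methoxymethoxy)phenyl]-3-hydroxy-3-[5-(methoxymethoxy)-2,2-dimethyl-8-(3-methylbut-2-enyl)-2H-chromen-6-yl]propan-1-one | O[C@@H](CC(=O)c1c(F)cc(OCOC)cc1OCOC)c1cc(CC=C(C)C)c2OC(C)(C)C=Cc2c1OCOC | intermediate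
20 | potassium (S)-3-[2-fluoro-4,6-bis(methoxymethoxy)phenyl]-1-[5-(methoxymethoxy)-2,2-dimethyl-8-(3-methylbut-2-enyl)-2H-chromen-6-yl]-3-oxopropan-1-olate | [K+].[O-][C@@H](CC(=O)c1c(F)cc(OCOC)cc1OCOC)c1cc(CC=C(C)C)c2OC(C)(C)C=Cc2c1OCOC | intermediate
21 | (S)-5,7-bis(methoxymethoxy)-2-[5-(methoxymethoxy)-2,2-dimethyl-8-(3-methylbut-2-enyl)-2H-chromen-6-yl]chroman-4-one | CC(C)=CCc1cc([C@@H]2CC(=O)c3c(OCOC)cc(OCOC)cc3O2)c(OCOC)c2c1OC(C)(C)C=C2 | intermediate
22 | (S)-5,7-dihydroxy-2-[5-hydroxy-2,2-dimethyl-8-(3-methylbut-2-enyl)-2H-chromen-6-yl]chroman-4-one | CC(C)=CCc1cc([C@@H]2CC(=O)c3c(O)cc(O)cc3O2)c(O)c2c1OC(C)(C)C=C2 | target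

## Step count and least certain steps

Total: 14 steps. Longest linear sequence: 11 steps (steps 4 to 14, from 7). The ring A branch contributes 3 steps (steps 1 to 3) before the union.

**Step 11 (key step).** Three things can go wrong: metalation of the arene next to fluorine followed by loss of LiF, slow opening of the epoxide by the hindered tertiary carbanion, and partial attack at the benzylic carbon of the electron-rich epoxide.
Fallback, from 1 and 12, returning at 19: the C2–C3 bond would be formed by an aldol addition instead of the C3–C4 bond by umpolung. Compound 1 would be C-acetylated (AcOH, BF3·OEt2, 90 °C) to 1-(2-fluoro-4,6-dihydroxyphenyl)ethanone F1, which would be protected (NaH, MOMCl, DMF) as 1-[2-fluoro-4,6-bis(methoxymethoxy)phenyl]ethanone F2 and converted with TMSOTf and Et3N into {1-[2-fluoro-4,6-bis(methoxymethoxy)phenyl]ethenyloxy}trimethylsilane F3. A Mukaiyama aldol addition of F3 to aldehyde 12, catalysed by the oxazaborolidinone Lewis acid made from N-tosyltryptophan and BuB(OH)2, would give (S)-1-[2-fluoro-4,6-bis(methoxymethoxy)phenyl]-3-[5-(methoxymethoxy)-2,2-dimethyl-8-(3-methylbut-2-enyl)-2H-chromen-6-yl]-3-(trimethylsilyloxy)propan-1-one F4. The catalyst antipode would be chosen to give the (S)-carbinol and the sense checked by Mosher ester analysis. Dilute HCl in THF at 0 °C would then remove the silyl group from F4 to give 19. This reserve makes C2 in the bond-forming step and so gives up the separation of stereocontrol from fragment union.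

**Step 13.** The alkoxide 20 is also an aldolate. Retro-aldol cleavage and recombination would erode the configuration at C2, and proton transfer to the enolate followed by loss of hydroxide would lead to the chalcone, which cannot cyclise.
Fallback, from 18, returning at 21: unmasking and ring closure would be inverted. The potassium alkoxide of 18 (KN(SiMe3)2, 18-crown-6, THF–DMF, 60 °C) has no carbonyl group, so neither side reaction exists. It would displace the fluoride, now activated only inductively, to give (S)-5,7-bis(methoxymethoxy)-2-[5-(methoxymethoxy)-2,2-dimethyl-8-(3-methylbut-2-enyl)-2H-chromen-6-yl]spiro[chromane-4,2'-[1,3]dithiane] F5. MeI and CaCO3 in aqueous MeCN would then hydrolyse F5 to 21.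

**Step 14.** Protic acid may ionise the C2–O1 bond, which is benzylic to a ring with ortho and para oxygen; this would open ring C and scramble C2. Acid may also add solvent across the prenyl or ring D alkene.
Fallback, from 21, returning at 22: TMSOTf and 2,2'-bipyridyl in CH2Cl2 at 0 °C would exchange each aryl methoxymethyl ether for a silyl ether without free protic acid, giving (S)-5,7-bis(trimethylsilyloxy)-2-[2,2-dimethyl-8-(3-methylbut-2-enyl)-5-(trimethylsilyloxy)-2H-chromen-6-yl]chroman-4-one F6. Water at neutral pH would then hydrolyse F6 to 22.

**Step 9.** The ortho acetal group on the aryl ketone may lower the facial discrimination of the catalyst or slow the hydride transfer, and long exposure to formic acid may start to cleave the acetal.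
Fallback, from 13, returning at 15: a kinetic resolution of the racemic chlorohydrin 13 with immobilised Candida antarctica lipase B and vinyl acetate in t-BuOMe at 30 °C. By the usual empirical rule for secondary carbinols the enzyme should acylate the (S)-enantiomer to (S)-2-chloro-1-[5-(methoxymethoxy)-2,2-dimethyl-8-(3-methylbut-2-enyl)-2H-chromen-6-yl]ethyl acetate F7 and leave 15, which would be separated by chromatography. At most half of the material can be carried on, but steps 8 and 9 are no longer needed.

**Step 6.** The prenyl group may be transferred through its substituted terminus, giving the 1,1-dimethylallyl isomer, and slow oxidative addition at the electron-rich bromide may allow protodebromination.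
Fallback, from 11, returning at 12: Stille coupling of 11 with Bu3SnCH2CH=CH2 and Pd(PPh3)4 would give 8-allyl-5-(methoxymethoxy)-2,2-dimethyl-2H-chromene-6-carbaldehyde F8, for which no regiochemical question exists. Cross-metathesis of F8 with 2-methylbut-2-ene (second-generation Grubbs catalyst, CH2Cl2, 40 °C) would give 12. The ring D alkene is cis-disubstituted beside a quaternary carbon and is not expected to take part.

## Further compounds

F1 | step 11 | 1-(2-fluoro-4,6-dihydroxyphenyl)ethanone | CC(=O)c1c(F)cc(O)cc1O
F2 | step 11 | 1-[2-fluoro-4,6-bis(methoxymethoxy)phenyl]ethanone | CC(=O)c1c(F)cc(OCOC)cc1OCOC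
F3 | step 11 | {1-[2-fluoro-4,6-bis(methoxymethoxy)phenyl]ethenyloxy}trimethylsilane | C=C(O[Si](C)(C)C)c1c(F)cc(OCOC)cc1OCOC
F4 | step 11 | (S)-1-[2-fluoro-4,6-bis(methoxymethoxy)phenyl]-3-[5-(methoxymethoxy)-2,2-dimethyl-8-(3-methylbut-2-enyl)-2H-chromen-6-yl]-3-(trimethylsilyloxy)propan-1-one | C[Si](C)(C)O[C@@H](CC(=O)c1c(F)cc(OCOC)cc1OCOC)c1cc(CC=C(C)C)c2OC(C)(C)C=Cc2c1OCOC
F5 | step 13 | (S)-5,7-bis(methoxymethoxy)-2-[5-(methoxymethoxy)-2,2-dimethyl-8-(3-methylbut-2-enyl)-2H-chromen-6-yl]spiro[chromane-4,2'-[1,3]dithiane] | CC(C)=CCc1cc([C@@H]2CC3(SCCCS3)c3c(OCOC)cc(OCOC)cc3O2)c(OCOC)c2c1OC(C)(C)C=C2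
F6 | step 14 | (S)-5,7-bis(trimethylsilyloxy)-2-[2,2-dimethyl-8-(3-methylbut-2-enyl)-5-(trimethylsilyloxy)-2H-chromen-6-yl]chroman-4-one | CC(C)=CCc1cc([C@@H]2CC(=O)c3c(O[Si](C)(C)C)cc(O[Si](C)(C)C)cc3O2)c(O[Si](C)(C)C)c2c1OC(C)(C)C=C2
F7 | step 9 | (S)-2-chloro-1-[5-(methoxymethoxy)-2,2-dimethyl-8-(3-methylbut-2-enyl)-2H-chromen-6-yl]ethyl acetate | CC(=O)O[C@H](CCl)c1cc(CC=C(C)C)c2OC(C)(C)C=Cc2c1OCOC
F8 | step 6 | 8-allyl-5-(methoxymethoxy)-2,2-dimethyl-2H-chromene-6-carbaldehyde | O=Cc1cc(CC=C)c2OC(C)(C)C=Cc2c1OCOC
A1 | alternative 1 | 2-(dimethoxymethyl)-4-(3-methylbut-2-enyl)-5-(triisopropylsilyloxy)phenol | COC(OC)c1cc(CC=C(C)C)c(O[Si](C(C)C)(C(C)C)C(C)C)cc1O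
A2 | alternative 2 | 2-diazo-1-{2,4-bis(tert-butyldimethylsilyloxy)-6-{[5-(tert-butyldimethylsilyloxy)-2,2-dimethyl-8-(3-methylbut-2-enyl)-2H-chromen-6-yl]methoxy}phenyl}ethanone | [N-]=[N+]=CC(=O)c1c(O[Si](C)(C)C(C)(C)C)cc(O[Si](C)(C)C(C)(C)C)cc1OCc1cc(CC=C(C)C)c2OC(C)(C)C=Cc2c1O[Si](C)(C)C(C)(C)C
A3 | alternative 2 | (S)-5,7,2'-tris-O-(tert-butyldimethylsilyl) derivative of the target | CC(C)(C)[Si](C)(C)Oc1cc(O[Si](C)(C)C(C)(C)C)c2C(=O)C[C@H](Oc2c1)c1cc(CC=C(C)C)c2OC(C)(C)C=Cc2c1O[Si](C)(C)C(C)(C)C
A4 | alternative 3 | (S)-5,7-bis(methoxymethoxy)-2-[2,2-dimethyl-5-(3-methylbut-2-enyloxy)-2H-chromen-6-yl]chroman-4-one | COCOc1cc(OCOC)c2C(=O)C[C@H](Oc2c1)c1ccc2OC(C)(C)C=Cc2c1OCC=C(C)C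
A5 | alternative 3 | (S)-5,7-bis-O-methoxymethyl derivative of the target | COCOc1cc(OCOC)c2C(=O)C[C@H](Oc2c1)c1cc(CC=C(C)C)c2OC(C)(C)C=Cc2c1O
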